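**Retrosynthetic overview**

Numbering (azulene): C3 = C(OH)(iPr), C3a = ring-fusion CH, C4 = CH–OCOAr, C5 = CH2, C6 = C(CH3)=, C7 = CH=, C8 = C=O, C8a = C(CH3); ring A = cyclopentane, ring B = cycloheptenone.
Last disconnections: the vanillate (acylation of the secondary C4–OH, phenol carried as its acetate) and a di-tert-butylsilylene that ties O3 and O4 of the syn-1,3-diol into a temporary ring C.
Key disconnection: C8a–C3a and C5–C4 are cut together, which opens both carbocycles; forward, a 2-ethoxypentadienyl cation (C8a–C8–C7–C6–C5) is captured by a cyclic silyl enol ether (C3a=C4), ring A closing first and ring B second in one operation.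
Enabling feature: the C8 ketone lies between quaternary C8a and the C7=C6(CH3)–C5H2 unit (a 2-oxypentadienyl cation after ionisation at C8a), and C3a–C4 with its syn oxygens at C3 and C4 is the enol of a β-hydroxy aldehyde that a six-membered O–Si–O ring can hold in the cis form.
The chain comes from a methyl ketone plus α-lithiated (E)-1-ethoxy-3-methylbuta-1,3-diene; the keto aldehyde comes from ozonolytic cleavage of the ring C=C of (S)-terpinen-4-ol, whose carbinol carbon becomes C3 and directs C3a, C4 and C8a.

Key step: step 5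

Remark: (S)-terpinen-4-ol is assumed to be purchasable in high enantiomeric purity; its carbinol centre is carried through unchanged, so its ee sets that of the target.

**Route**

Step 1
Reactants: 1 (S)-(+)-terpinen-4-ol [(1S)-4-methyl-1-(propan-2-yl)cyclohex-3-en-1-ol]
Product: 3 (3S)-3-hydroxy-6-oxo-3-(propan-2-yl)heptanal, via secondary ozonide 2 (not isolated)
Conditions: O3, CH2Cl2, −78 °C; then Me2S, −78 °C to rt; used crude
Reagents that add atoms: ozone, O=[O+][O-]
Why: Ozonolysis with reductive work-up cleaves the only C=C bond, turning the trisubstituted ring alkene into a methyl ketone and an aldehyde while the carbinol stereocentre is not touched.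

Step 2
Reactants: 3 (3S)-3-hydroxy-6-oxo-3-(propan-2-yl)heptanal
Product: 5 (4R)-2,2-di-tert-butyl-4-(3-oxobutyl)-4-(propan-2-yl)-4H-1,3,2-dioxasiline, via silyl monotriflate 4 (not isolated)
Conditions: tBu2Si(OTf)2 (1.05 equiv), Et3N, CH2Cl2, −78 °C to 0 °C
Reagents that add atoms: di-tert-butylsilyl bis(trifluoromethanesulfonate), CC(C)(C)[Si](OS(=O)(=O)C(F)(F)F)(OS(=O)(=O)C(F)(F)F)C(C)(C)C
Why: O-Silylation of the tertiary alcohol followed by intramolecular amine-mediated enol silylation of the aldehyde (silyl triflate soft enolisation) should close the six-membered ring, which can only hold a cis enol ether, the aldehyde reacting before the methyl ketone because it is more electrophilic and gives the six- rather than the seven-membered ring.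

Step 3
Reactants: 6 1,1-diethoxy-3-methylbut-2-ene (3-methylbut-2-enal diethyl acetal)
Product: 7 (1E)-1-ethoxy-3-methylbuta-1,3-diene
Conditions: TsOH (cat.), quinoline (cat.), 140 °C, ethanol distilled off; fractional distillation
Reagents that add atoms: none
Why: Acid-catalysed 1,4-elimination of ethanol from the α,β-unsaturated acetal (oxocarbenium ion, loss of a γ-proton) gives the 1-alkoxydiene, the (E) isomer being favoured under these equilibrating conditions.

Step 4
Reactants: 7 (1E)-1-ethoxy-3-methylbuta-1,3-diene; 5 (4R)-2,2-di-tert-butyl-4-(3-oxobutyl)-4-(propan-2-yl)-4H-1,3,2-dioxasiline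
Product: 10 (4R)-2,2-di-tert-butyl-4-[(4E)-4-ethoxy-3-hydroxy-3,6-dimethylhepta-4,6-dien-1-yl]-4-(propan-2-yl)-4H-1,3,2-dioxasiline (both carbinol epimers), via lithiodiene 8 (not isolated), via lithium alkoxide 9 (not isolated)
Conditions: 7, t-BuLi, THF, −78 °C to −40 °C; then 5, −78 °C; then H2O; chromatography on Et3N-deactivated silica
Reagents that add atoms: none
Why: α-Lithiation of the alkenyl ether is stereoretentive, so lithium sits cis to the isopropenyl group, and 1,2-addition of this alkenyllithium to the methyl ketone gives the tertiary alcohol with the quaternary carbon cis to the isopropenyl group across the enol ether C=C (the carbinol centre is ionised in step 5, so both epimers are used).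

Step 5
Reactants: 10 (4R)-2,2-di-tert-butyl-4-[(4E)-4-ethoxy-3-hydroxy-3,6-dimethylhepta-4,6-dien-1-yl]-4-(propan-2-yl)-4H-1,3,2-dioxasiline
Product: 15 (3R,3aS,4R,8aS)-3,4-O-(di-tert-butylsilanediyl)-3,4-dihydroxy-6,8a-dimethyl-3-(propan-2-yl)-2,3,3a,4,5,8a-hexahydroazulen-8(1H)-one, via tertiary triflate 11 (not isolated), via ethoxypentadienyl cation 12 (not isolated), via silyloxocarbenium ion 13 (not isolated), via ethyl oxocarbenium ion 14 (not isolated)
Conditions: Tf2O, 2,6-lutidine, CH2Cl2, −78 °C; then H2O, NaHCO3, −78 °C to 0 °C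
Reagents that add atoms: water, O
Why: Proposed new method: O-triflation and ionisation of the tertiary alcohol give the 2-ethoxypentadienyl cation 12, whose tertiary terminus is attacked by the β-carbon of the tethered silyl enol ether (ring A, 5-exo-trig) to give the cyclic silyloxocarbenium ion 13, which is captured by the CH2 terminus of the 1-ethoxydiene in a vinylogous Mukaiyama-type addition (ring B, 7-(enolendo)-exo-trig), and water then hydrolyses the ethyl oxocarbenium ion 14 to the enone. The closest known reaction types are the intramolecular (4+3) cycloadditions of 2-alkoxyallyl cations generated from 2-alkoxyallylic alcohols with Tf2O and 2,6-lutidine, and the stepwise (5+2) annulation of enol silyl ethers with Co2(CO)6-stabilised propargyl cations that carry an allylsilane; the new element is a 2-alkoxypentadienyl cation as the five-carbon partner. C3a is set by the dioxasiline ring: the cation can reach the enol ether only on the face that carries the tether, so the new bond is cis to the tether and the isopropyl group ends cis to the ring-fusion hydrogen. C8a is set by sterics: the planar ethoxydienyl arm should point away from the di-tert-butylsilylene ring with the methyl group over it, which places C8 trans to C4 (trans ring fusion). C4 is set by the six-membered cyclic oxocarbenium ion, which the dienyl terminus can reach only from the face of C8a, so the C4–O and C3–O bonds end cis and both stay on silicon. The step needs C- over O-capture and seven- over five-ring closure, and these are secured by the cis geometry of the enol ether C=C from step 4, by the ethyl cap on the enol oxygen and by the unfavourable 5-(enolendo) alternative.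

Step 6
Reactants: 15 (3R,3aS,4R,8aS)-3,4-O-(di-tert-butylsilanediyl)-3,4-dihydroxy-6,8a-dimethyl-3-(propan-2-yl)-2,3,3a,4,5,8a-hexahydroazulen-8(1H)-one
Product: 16 (3R,3aS,4R,8aS)-3,4-dihydroxy-6,8a-dimethyl-3-(propan-2-yl)-2,3,3a,4,5,8a-hexahydroazulen-8(1H)-one
Conditions: HF·pyridine, THF/pyridine, 0 °C to rt
Reagents that add atoms: none
Why: Fluoride cleavage of both Si–O bonds of the silylene under buffered, non-basic conditions should free the 1,3-diol without retro-aldol-type opening or β-elimination of the δ-hydroxy enone.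

Step 7
Reactants: 17 4-acetoxy-3-methoxybenzoic acid
Product: 18 4-acetoxy-3-methoxybenzoyl chloride
Conditions: (COCl)2, DMF (cat.), CH2Cl2, 0 °C to rt; concentrated and used directly
Reagents that add atoms: oxalyl chloride, O=C(Cl)C(Cl)=O
Why: Acid chloride formation through the catalytic Vilsmeier-type chloroiminium species leaves the aryl acetate untouched.

Step 8
Reactants: 16 (3R,3aS,4R,8aS)-3,4-dihydroxy-6,8a-dimethyl-3-(propan-2-yl)-2,3,3a,4,5,8a-hexahydroazulen-8(1H)-one; 18 4-acetoxy-3-methoxybenzoyl chloride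
Product: 19 [(3R,3aS,4R,8aS)-3-hydroxy-6,8a-dimethyl-8-oxo-3-(propan-2-yl)-1,2,3,3a,4,5,8,8a-octahydroazulen-4-yl] 4-acetoxy-3-methoxybenzoate
Conditions: pyridine, DMAP (cat.), CH2Cl2, 0 °C to rt
Reagents that add atoms: none
Why: DMAP-catalysed acylation should select the secondary over the tertiary hydroxyl on steric grounds and proceeds with retention at C4.

Step 9
Reactants: 19 [(3R,3aS,4R,8aS)-3-hydroxy-6,8a-dimethyl-8-oxo-3-(propan-2-yl)-1,2,3,3a,4,5,8,8a-octahydroazulen-4-yl] 4-acetoxy-3-methoxybenzoate
Product: 20 [(3R,3aS,4R,8aS)-3-hydroxy-6,8a-dimethyl-8-oxo-3-(propan-2-yl)-1,2,3,3a,4,5,8,8a-octahydroazulen-4-yl] 4-hydroxy-3-methoxybenzoate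
Conditions: NH4OAc, MeOH/H2O (4:1), rt
Reagents that add atoms: none
Why: The aryl acetate is a far better acyl donor than the hindered alkyl benzoate, so near-neutral solvolysis should remove only the phenolic acetate and avoid base-induced vinylogous β-elimination of the aroyloxy group.

**Compound list**

1 | (S)-(+)-terpinen-4-ol, (1S)-4-methyl-1-(propan-2-yl)cyclohex-3-en-1-ol | CC1=CC[C@](O)(C(C)C)CC1 | starting material
2 | secondary ozonide of 1 (1,2,4-trioxolane across the former C=C, mixture at the two acetal carbons) | CC12CC[C@@](O)(C(C)C)CC(OO1)O2 | intermediate (not isolated)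
3 | (3S)-3-hydroxy-6-oxo-3-(propan-2-yl)heptanal | O=CC[C@](O)(C(C)C)CCC(C)=O | intermediate
4 | tertiary di-tert-butyl(triflyloxy)silyl ether of 3 | O=CC[C@](O[Si](OS(=O)(=O)C(F)(F)F)(C(C)(C)C)C(C)(C)C)(C(C)C)CCC(C)=O | intermediate (not isolated)
5 | (4R)-2,2-di-tert-butyl-4-(3-oxobutyl)-4-(propan-2-yl)-4H-1,3,2-dioxasiline | CC(=O)CC[C@@]1(C(C)C)C=CO[Si](C(C)(C)C)(C(C)(C)C)O1 | intermediate
6 | 1,1-diethoxy-3-methylbut-2-ene | CCOC(OCC)C=C(C)C | starting material
7 | (1E)-1-ethoxy-3-methylbuta-1,3-diene | CCO/C=C/C(C)=C | intermediate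
8 | 1-ethoxy-1-lithio-3-methylbuta-1,3-diene, lithium cis to the isopropenyl group | CCO/C([Li])=C/C(C)=C | intermediate (not isolated)
9 | lithium alkoxide of 10 | C=C(C)/C=C(/OCC)C(C)([O-])CC[C@@]1(C(C)C)C=CO[Si](C(C)(C)C)(C(C)(C)C)O1.[Li+] | intermediate (not isolated)
10 | (4R)-2,2-di-tert-butyl-4-[(4E)-4-ethoxy-3-hydroxy-3,6-dimethylhepta-4,6-dien-1-yl]-4-(propan-2-yl)-4H-1,3,2-dioxasiline, both carbinol epimers | C=C(C)/C=C(/OCC)C(C)(O)CC[C@@]1(C(C)C)C=CO[Si](C(C)(C)C)(C(C)(C)C)O1 | intermediate
11 | tertiary triflate of 10 | C=C(C)/C=C(/OCC)C(C)(OS(=O)(=O)C(F)(F)F)CC[C@@]1(C(C)C)C=CO[Si](C(C)(C)C)(C(C)(C)C)O1 | intermediate (not isolated)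
12 | 2-ethoxypentadienyl cation (triflate) from 11 | C=C(C)/C=C(/OCC)[C+](C)CC[C@@]1(C(C)C)C=CO[Si](C(C)(C)C)(C(C)(C)C)O1.[O-]S(=O)(=O)C(F)(F)F | intermediate (not isolated)
13 | cyclopentane-fused cyclic silyloxocarbenium ion (triflate), ring A closed | C=C(C)/C=C(/OCC)[C@@]1(C)CC[C@]2(C(C)C)O[Si](C(C)(C)C)(C(C)(C)C)[O+]=C[C@H]12.[O-]S(=O)(=O)C(F)(F)F | intermediate (not isolated)
14 | tricyclic O-ethyl oxocarbenium ion (triflate), rings A and B closed | O1[C@@H]2CC(C)=CC(=[O+]CC)[C@@]3(C)CC[C@@](O[Si]1(C(C)(C)C)C(C)(C)C)(C(C)C)[C@H]23.[O-]S(=O)(=O)C(F)(F)F | intermediate (not isolated)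
15 | (3R,3aS,4R,8aS)-3,4-O-(di-tert-butylsilanediyl)-3,4-dihydroxy-6,8a-dimethyl-3-(propan-2-yl)-2,3,3a,4,5,8a-hexahydroazulen-8(1H)-one (trans-fused; 3-O, 4-O and 8a-CH3 on one face, 3a-H on the other) | O1[C@@H]2CC(C)=CC(=O)[C@@]3(C)CC[C@@](O[Si]1(C(C)(C)C)C(C)(C)C)(C(C)C)[C@H]23 | intermediate
16 | (3R,3aS,4R,8aS)-3,4-dihydroxy-6,8a-dimethyl-3-(propan-2-yl)-2,3,3a,4,5,8a-hexahydroazulen-8(1H)-one | O[C@@H]1CC(C)=CC(=O)[C@@]2(C)CC[C@@](O)(C(C)C)[C@H]12 | intermediate
17 | 4-acetoxy-3-methoxybenzoic acid | COc1cc(C(=O)O)ccc1OC(C)=O | starting material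
18 | 4-acetoxy-3-methoxybenzoyl chloride | COc1cc(C(Cl)=O)ccc1OC(C)=O | intermediate
19 | [(3R,3aS,4R,8aS)-3-hydroxy-6,8a-dimethyl-8-oxo-3-(propan-2-yl)-1,2,3,3a,4,5,8,8a-octahydroazulen-4-yl] 4-acetoxy-3-methoxybenzoate | COc1cc(C(=O)O[C@@H]2CC(C)=CC(=O)[C@@]3(C)CC[C@@](O)(C(C)C)[C@H]23)ccc1OC(C)=O | intermediate
20 | [(3R,3aS,4R,8aS)-3-hydroxy-6,8a-dimethyl-8-oxo-3-(propan-2-yl)-1,2,3,3a,4,5,8,8a-octahydroazulen-4-yl] 4-hydroxy-3-methoxybenzoate | COc1cc(C(=O)O[C@@H]2CC(C)=CC(=O)[C@@]3(C)CC[C@@](O)(C(C)C)[C@H]23)ccc1O | target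

**Step count and risks**

Total step count: 9. Longest linear sequence: 7 (steps 1, 2, 4, 5, 6, 8, 9).

Steps most likely to fail:

1. Step 5 (Proposed new method). The first ring closure may take the wrong facial orientation of the cation and give the cis-fused isomer. The cation may also be lost to 4π-electrocyclisation or proton loss before C–C bond formation, or the cascade may stall after ring A with release of the aldehyde. The fallback uses known reaction types only; it sets out from 1 and comes back at 16. Compound 1 is silylated (TESOTf, 2,6-lutidine) to the triethylsilyl ether F1. Ozonolysis (O3, then Me2S) gives the keto aldehyde F2. Amine-catalysed intramolecular aldol condensation (piperidinium acetate, benzene, 60 °C) gives the cyclopentenecarbaldehyde F3. Copper-mediated conjugate addition of lithiodiene 8 (CuBr·SMe2, TMSCl, THF, −78 °C) builds the quaternary carbon and gives the trimethylsilyl enol ether F4. Hydrolysis (KF, MeOH), with equilibration of the formyl-bearing carbon, gives the aldehyde F5. An intramolecular vinylogous Mukaiyama-type aldol addition (BF3·OEt2, CH2Cl2, −78 °C, aqueous work-up) closes ring B to the hydroxy enone F6. HF·pyridine removes the triethylsilyl group to give 16. Facial selectivity in the conjugate addition and the aldol step is not secured by a ring in this sequence, so isomers may have to be separated.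

2. Step 2. The tertiary β-hydroxy aldehyde may dehydrate or undergo retro-aldol cleavage under the amine and silyl triflate, or the methyl ketone may be enol-silylated in competition. The fallback installs silicon before the aldehyde exists; it sets out from 1 and comes back at 5. Compound 1 is treated with tBu2Si(OTf)2 and 2,6-lutidine, and the remaining Si–OTf bond is hydrolysed on work-up to the silanol F7. Ozonolysis (O3, then Me2S) unmasks the aldehyde, which the silanol should trap as the six-membered cyclic silyl hemiacetal F8. Dehydration of this lactol-type hydroxyl by mesylation and elimination (MsCl, Et3N, then DBU), as in the conversion of lactols into cyclic enol ethers, gives 5.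

3. Step 9. Removal of the phenolic acetate may be accompanied by vinylogous β-elimination of the aroyloxy group (E1cB through the γ-position of the enone) or by acyl migration. The fallback replaces the acetate by a silyl ether that is cleaved with fluoride; it sets out from 16 and comes back at 20. Commercial vanillic acid is bis-silylated (TBSCl, imidazole, DMF) to the silyl ester F9. The silyl ester is hydrolysed (K2CO3, aqueous MeOH) to the acid F10, which is converted into its chloride F11 ((COCl)2, DMF cat.). Acylation of 16 (pyridine, DMAP) gives the aryl silyl ether F12, and HF·pyridine in THF/pyridine frees the phenol without base to give 20.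

Further compounds
F1 | step 5 | (1S)-triethyl{[4-methyl-1-(propan-2-yl)cyclohex-3-en-1-yl]oxy}silane | CC1=CC[C@](O[Si](CC)(CC)CC)(C(C)C)CC1
F2 | step 5 | (3S)-6-oxo-3-(propan-2-yl)-3-[(triethylsilyl)oxy]heptanal | O=CC[C@](O[Si](CC)(CC)CC)(C(C)C)CCC(C)=O
F3 | step 5 | (5R)-2-methyl-5-(propan-2-yl)-5-[(triethylsilyl)oxy]cyclopent-1-ene-1-carbaldehyde | O=CC1=C(C)CC[C@@]1(O[Si](CC)(CC)CC)C(C)C
F4 | step 5 | trimethylsilyl enol ether of F5 (conjugate adduct) | C[Si](C)(C)OC=C1[C@](O[Si](CC)(CC)CC)(C(C)C)CC[C@]1(C)/C(OCC)=C\C(C)=C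
F5 | step 5 | 2-(1-ethoxy-3-methylbuta-1,3-dien-1-yl)-2-methyl-5-(propan-2-yl)-5-[(triethylsilyl)oxy]cyclopentane-1-carbaldehyde, formyl cis to the methyl and silyloxy groups | O=C[C@H]1[C@](O[Si](CC)(CC)CC)(C(C)C)CC[C@]1(C)/C(OCC)=C\C(C)=C
F6 | step 5 | 3-O-triethylsilyl ether of 16 | O[C@@H]1CC(C)=CC(=O)[C@@]2(C)CC[C@@](O[Si](CC)(CC)CC)(C(C)C)[C@H]12
F7 | step 2 | di-tert-butyl{[(1S)-4-methyl-1-(propan-2-yl)cyclohex-3-en-1-yl]oxy}silanol | CC1=CC[C@](O[Si](O)(C(C)(C)C)C(C)(C)C)(C(C)C)CC1
F8 | step 2 | (4S)-2,2-di-tert-butyl-4-(3-oxobutyl)-4-(propan-2-yl)-1,3,2-dioxasilinan-6-ol (cyclic silyl hemiacetal) | CC(=O)CC[C@@]1(C(C)C)CC(O)O[Si](C(C)(C)C)(C(C)(C)C)O1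
F9 | step 9 | tert-butyldimethylsilyl 4-[(tert-butyldimethylsilyl)oxy]-3-methoxybenzoate | COc1cc(C(=O)O[Si](C)(C)C(C)(C)C)ccc1O[Si](C)(C)C(C)(C)C
F10 | step 9 | 4-[(tert-butyldimethylsilyl)oxy]-3-methoxybenzoic acid | COc1cc(C(=O)O)ccc1O[Si](C)(C)C(C)(C)C
F11 | step 9 | 4-[(tert-butyldimethylsilyl)oxy]-3-methoxybenzoyl chloride | COc1cc(C(Cl)=O)ccc1O[Si](C)(C)C(C)(C)C
F12 | step 9 | O-tert-butyldimethylsilyl ether of 20 at the phenol | COc1cc(C(=O)O[C@@H]2CC(C)=CC(=O)[C@@]3(C)CC[C@@](O)(C(C)C)[C@H]23)ccc1O[Si](C)(C)C(C)(C)C
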